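- The amount of Z in a flask at a given time is what has been made less what has since been lost, so a share of the charge needs a measure of loss as well as of making.

| flask | G | E | Z | time |
|---|---|---|---|---|
| grey | 1.00 M | 2.00 M |  |  |
| amber | 0.600 M | 1.60 M |  |  |
| teal | 1.00 M | 2.00 M | 0.300 M |  |
| red | 2.00 M | 2.00 M |  |  |
| violet | 0.500 M | 6.00 M |  | 11 min |

| grey run: time / min | grey run: [Z] / M | amber run: time / min | amber run: [Z] / M | teal run: time / min | teal run: [Z] / M | red run: time / min | red run: [Z] / M |
|---|---|---|---|---|---|---|---|
| 0.44 | 0.012 | 0.44 | 0 | 0.44 | 0.311 | 0.44 | 0.006 |
| 0.98 | 0.020 | 0.98 | 0.001 | 0.98 | 0.305 | 0.98 | 0.051 |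
| 2.2 | 0.058 | 2.2 | 0.032 | 2.2 | 0.333 | 2.2 | 0.160 |
| 4.9 | 0.191 | 4.9 | 0.116 | 4.9 | 0.406 | 4.9 | 0.433 |
| 11 | 0.339 | 11 | 0.188 | 11 | 0.422 | 11 | 0.875 |

(each reading ± 0.01 M)

- the power of [G] that the first rate follows, about the charge of the grey run; measure it at two percent of G made into Z (one fixed amount of Z, the same in the runs compared)
- the power of [E] that the first rate follows, about the charge of the grey run; measure it at two percent of G made into Z
- Z in the violet run at 11 min, as a share of the G charged

- Overall: G + E -> Z.
- Constant volume, constant temperature.
- An order is taken over about fifteen percent of the charge, up and down.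

- The teal run differs from the grey run by the 0.300 M of Z in its charge, and at 11 min teal reads 0.0830 M above grey, so 27.7% of the added Z is found again, a reading that carries the scatter of both runs.
- This reckoning takes the loss as first order in [E]; with E in excess in the violet run, that makes the loss of Z pseudo-first-order.
- Define the loss number D as the natural logarithm of the Z added in teal over the excess found at 11 min, multiplied by the E charged in violet over the E charged in grey: D = 3.85.
- At one end, Z made at the very start keeps the share exp(−D), which is 2.12%.
- At the other end, G turns wholly and evenly up to 11 min, and the share is one minus exp(−D), over D, which is 25.4%.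
- No run so far was charged like violet, so no reading places it between the ends; this reckoning takes their geometric mean as a plain choice and commits to 7.33% for violet.
- The forecast gives 1.2 for the order in G, 0 for the order in E and 25% for violet, on the ground that “Z is therefore an inhibitor, or the reaction is partly reversible”.
- Turned round, a violet share as high as the forecast's stands at the even end of this reckoning, with G wholly turned; the committed share is lower than the forecast's.
- The flask gives 0.68 for the order in G, 0.49 for the order in E and 6.09% for violet.

    G + E → J (0.1242 L mol⁻¹ min⁻¹)
    J → Z (0.1662 min⁻¹)
    Z + E → Q (0.1362 L mol⁻¹ min⁻¹)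
    G + E + Z → 2 Z (0.1680 L² mol⁻² min⁻¹)

- The main reason for the low violet share is the conversion of Z and E into Q: the simulated violet run without that step holds 81.0% at 11 min, against 6.09% as it stands. Violet therefore keeps 7.52% of that amount, which lies above 2.12% and below 25.4%. Applied to the simulated violet run without the conversion of Z and E into Q, the joined share of 7.33% turns 81.0% into 5.94%, and violet as it stands gives 6.09%.

(Readings and results are calculated with made-up constants, noise included.)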